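**Strategy.** Everything rests on disconnecting the C2–C3 bond of the dihydrofuran ring (ring B of the 2-aryl-2,3-dihydrobenzofuran). C2 is a methine flanked by O1 and the guaiacyl ring, so in a benzyl aryl ether precursor its C–H bond is hydridic; C3, at ester oxidation level, can be a rhodium carbene carbon. One chiral dirhodium-catalysed 1,5 C–H insertion of an ortho-(benzyloxy)aryl diazoacetate therefore closes ring B through the C2–C3 bond and fixes C2, while C3 is later set trans by epimerisation before reduction to CH2OH. The lactone is then built on this fragment by a three-component conjugate addition–benzylation on a chiral butenolide.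

Key step: step 3

Remark 1: the sense of induction in step 3 is assumed by analogy with 2-(benzyloxy)aryl diazoacetates, for which the (S)-configured phthaloyl-tert-leucinate dirhodium catalysts are taken to give the (2R) series; Rh2(R-PTTL)4 is therefore specified for (2S), and the antipodal catalyst would be used if the sense proved opposite.
Remark 2: butenolide 14 is treated as purchasable; otherwise it is available from furfural by photo-oxygenation and acetalisation with (−)-menthol.

**Step 1**
Reactants: 1 5-iodovanillin; 2 [4-(benzyloxy)-3-methoxyphenyl]methanol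
Product: 3 4-{[4-(benzyloxy)-3-methoxybenzyl]oxy}-3-iodo-5-methoxybenzaldehyde
Conditions: PPh3, DIAD, THF, 0 °C → rt
Reagents that add atoms: none
Why: Mitsunobu etherification, in which the acidic, formyl-activated phenol of 1 displaces the oxyphosphonium salt of the primary benzylic alcohol 2 under neutral conditions that leave the aldehyde and the iodide untouched; no stereocentre is formed.

**Step 2**
Reactants: 3 iodo aldehyde; 4 ethyl diazoacetate
Product: 5 ethyl 2-(2-{[4-(benzyloxy)-3-methoxybenzyl]oxy}-5-formyl-3-methoxyphenyl)-2-diazoacetate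
Conditions: Pd(PPh3)4 (5 mol %), Ag2CO3 (0.5 equiv), Et3N, toluene, rt
Reagents that add atoms: none
Why: Palladium-catalysed cross-coupling of an aryl iodide with the C–H bond of an acceptor diazo ester (oxidative addition of the zerovalent palladium complex, silver-assisted iodide abstraction, deprotonative transfer of the diazoacetate to palladium, reductive elimination), which keeps the diazo group and is helped by the electron-poor, formyl-bearing arene.

**Step 3**
Reactants: 5 aryl diazoacetate
Product: 6 ethyl (2S,3R)-2-[4-(benzyloxy)-3-methoxyphenyl]-5-formyl-7-methoxy-2,3-dihydro-1-benzofuran-3-carboxylate (2,3-cis)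
Conditions: Rh2(R-PTTL)4 [dirhodium tetrakis(N-phthaloyl-(R)-tert-leucinate)] (2 mol %), toluene, −60 °C, high dilution
Reagents that add atoms: none
Why: The dirhodium tetracarboxylate (divalent rhodium) extrudes N2 from 5 to give an electrophilic donor/acceptor rhodium carbene at the future C3, which inserts through a concerted, hydride-transfer-like three-centre transition state into a C–H bond of the ortho O–CH2Ar group and so forms the C2–C3 bond. The closest known reaction type is the enantioselective intramolecular C–H insertion of 2-(2-benzyloxyphenyl)-2-diazoacetates with phthaloyl-tert-leucinate dirhodium catalysts, which gives cis-2-aryl-2,3-dihydrobenzofuran-3-carboxylates. Ring B closes as a five-membered ring by 1,5 insertion along C3–C3a–C7a–O1–C2. C2 (S) is set by the chiral carboxylate pocket, which selects one of the two enantiotopic benzylic hydrogens, and C3 (R, cis) follows kinetically from the geometry of the concerted insertion and is inverted to trans in step 4. The step needs site- and chemoselectivity of the carbene: only this CH2 can be reached through a five-membered transition state, it is activated by O1 and by the 4-benzyloxy-3-methoxyphenyl ring, and low temperature with high dilution should suppress carbene dimerisation and ylide formation at the formyl group.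

**Step 4**
Reactants: 6 cis ester aldehyde
Product: 9 trans diol [(2S,3R)-2-[4-(benzyloxy)-3-methoxyphenyl]-7-methoxy-2,3-dihydro-1-benzofuran-3,5-diyl]dimethanol, via cis hydroxy ester 7 (not isolated), via trans hydroxy ester 8 (not isolated)
Conditions: NaBH4, EtOH/THF, 0 °C; NaOEt (0.3 equiv), rt; then LiBH4, rt
Reagents that add atoms: none
Why: Chemoselective borohydride reduction of the aldehyde first removes the acceptor para to O1 (so that base cannot open ring B by retro-oxa-Michael and scramble C2), ethoxide then epimerises C3 through the ester enolate to the thermodynamically favoured 2,3-trans ester with C2 untouched, and LiBH4 reduces the ester to the hydroxymethyl group with retention at C3.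

**Step 5**
Reactants: 9 trans diol
Product: 10 {(2S,3R)-2-[4-(benzyloxy)-3-methoxyphenyl]-5-(bromomethyl)-7-methoxy-2,3-dihydro-1-benzofuran-3-yl}methanol
Conditions: NBS, Me2S (reagent preformed), CH2Cl2, −20 → 0 °C
Reagents that add atoms: N-bromosuccinimide, O=C1CCC(=O)N1Br
Why: Corey–Kim halogenation, in which only the benzylic alkoxysulfonium ion (para to O1) is displaced by bromide while that of the saturated primary alcohol reverts to the alcohol on work-up, so the two hydroxymethyl groups are told apart without a protecting group.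

**Step 6**
Reactants: 10 bromo alcohol
Product: 11 triethylsilyl ether of 10
Conditions: TESOTf, 2,6-lutidine, CH2Cl2, −78 °C
Reagents that add atoms: triethylsilyl trifluoromethanesulfonate, CC[Si](CC)(CC)OS(=O)(=O)C(F)(F)F
Why: Silylation with a silyl triflate and a hindered pyridine base at low temperature should not quaternise the benzylic bromide, and the triethylsilyl ether masks the acidic OH for the enolate alkylation yet falls off in the acidic lactonisation of step 9.

**Step 7**
Reactants: 12 4-(benzyloxy)-3-methoxybenzaldehyde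
Product: 13 2-[4-(benzyloxy)-3-methoxyphenyl]-1,3-dithiane
Conditions: HS(CH2)3SH, BF3·OEt2 (cat.), CH2Cl2, 0 °C → rt
Reagents that add atoms: propane-1,3-dithiol, SCCCS
Why: Lewis-acid-catalysed dithioacetalisation gives the Corey–Seebach acyl anion equivalent for the later aroyl carbon.

**Step 8**
Reactants: 13 aryl dithiane; 14 (5R)-5-[(1R,2S,5R)-menthyloxy]furan-2(5H)-one; 11 benzylic bromide
Product: 17 (3R,4R,5R)-3-(benzofuranylmethyl)-4-(2-aryl-1,3-dithian-2-yl)-5-(menthyloxy)oxolan-2-one, via lithiated dithiane 15 (not isolated), via lithium enolate 16 (not isolated)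
Conditions: n-BuLi, THF, −78 → −20 °C; 14, −78 °C; then 11, DMPU, −78 °C → rt
Reagents that add atoms: none
Why: Tandem Michael addition–enolate alkylation with Corey–Seebach umpolung, in which the lithiated dithiane adds 1,4 to the butenolide anti to the menthyloxy group (sets lactone C4, R) and the resulting lithium enolate is benzylated by 11 anti to the bulky dithianyl group (sets C3, R), so the acetal centre relays both new stereocentres as the 3,4-trans-4,5-trans adduct.

**Step 9**
Reactants: 17 tandem adduct
Product: 19 (3R,4R)-4-{2-[4-(benzyloxy)-3-methoxyphenyl]-1,3-dithian-2-yl}-3-{[(2S,3R)-2-[4-(benzyloxy)-3-methoxyphenyl]-3-(hydroxymethyl)-7-methoxy-2,3-dihydro-1-benzofuran-5-yl]methyl}oxolan-2-one, via seco hydroxy acid 18 (not isolated)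
Conditions: KOH, NaBH4, EtOH/THF/H2O, rt; then 2 M HCl to pH 1, rt
Reagents that add atoms: none
Why: Saponification opens the pseudo-ester lactone to a carboxylate and a hemiacetal that loses menthoxide to an aldehyde, which borohydride reduces in situ, and acidification then lactonises the 4-hydroxy acid and hydrolyses the triethylsilyl ether, the two lactone stereocentres being untouched because the carboxylate alpha-carbon is not enolisable and the aldehyde is reduced faster than it epimerises.

**Step 10**
Reactants: 19 dithianyl lactone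
Product: 20 (3R,4R)-4-[4-(benzyloxy)-3-methoxybenzoyl]-3-{[(2S,3R)-2-[4-(benzyloxy)-3-methoxyphenyl]-3-(hydroxymethyl)-7-methoxy-2,3-dihydro-1-benzofuran-5-yl]methyl}oxolan-2-one
Conditions: Hg(ClO4)2, CaCO3, THF/H2O, 0 °C
Reagents that add atoms: water, O
Why: Thiophilic hydrolysis of the dithiane by divalent mercury under carbonate buffering unmasks the aryl ketone without acid, so the benzyl ethers, the lactone and ring B should survive and the ketone alpha-centre stays in the favoured 3,4-trans arrangement.

**Step 11**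
Reactants: 20 keto lactone
Product: 21 (3R,4R)-4-{(R)-[4-(benzyloxy)-3-methoxyphenyl](hydroxy)methyl}-3-{[(2S,3R)-2-[4-(benzyloxy)-3-methoxyphenyl]-3-(hydroxymethyl)-7-methoxy-2,3-dihydro-1-benzofuran-5-yl]methyl}oxolan-2-one
Conditions: (S)-Me-CBS (20 mol %), BH3·SMe2, THF, −20 °C; MeOH
Reagents that add atoms: none
Why: Corey–Bakshi–Shibata reduction, in which the (S)-oxazaborolidine binds the ketone with the aryl group as the large substituent and delivers hydride to the face that gives the (R)-carbinol; reagent control is needed because Felkin–Anh addition to this alpha-branched ketone is expected to favour the (S)-epimer, while the lactone is not reduced at this temperature and the free primary alcohol only consumes hydride.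

**Step 12**
Reactants: 21 dibenzyl ether
Product: 22 target (CNP0233460.1)
Conditions: H2 (1 atm), 10% Pd/C, EtOAc, rt
Reagents that add atoms: none
Why: Hydrogenolysis of the two aryl benzyl ethers under neutral conditions should be much faster than cleavage of the secondary benzylic alcohol or of the C2–O1 bond of ring B, so both phenols are freed without touching any stereocentre.

**Compound list**
1 | 5-iodovanillin (4-hydroxy-3-iodo-5-methoxybenzaldehyde) | COc1cc(C=O)cc(I)c1O | starting material
2 | [4-(benzyloxy)-3-methoxyphenyl]methanol | COc1cc(CO)ccc1OCc1ccccc1 | starting material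
3 | 4-{[4-(benzyloxy)-3-methoxybenzyl]oxy}-3-iodo-5-methoxybenzaldehyde | COc1cc(C=O)cc(I)c1OCc1ccc(OCc2ccccc2)c(OC)c1 | intermediate
4 | ethyl diazoacetate | CCOC(=O)C=[N+]=[N-] | starting material
5 | ethyl 2-(2-{[4-(benzyloxy)-3-methoxybenzyl]oxy}-5-formyl-3-methoxyphenyl)-2-diazoacetate | CCOC(=O)C(=[N+]=[N-])c1cc(C=O)cc(OC)c1OCc1ccc(OCc2ccccc2)c(OC)c1 | intermediate
6 | ethyl (2S,3R)-2-[4-(benzyloxy)-3-methoxyphenyl]-5-formyl-7-methoxy-2,3-dihydro-1-benzofuran-3-carboxylate (cis) | COc1cc([C@H]2Oc3c(OC)cc(C=O)cc3[C@H]2C(=O)OCC)ccc1OCc1ccccc1 | intermediate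
7 | ethyl (2S,3R)-2-[4-(benzyloxy)-3-methoxyphenyl]-5-(hydroxymethyl)-7-methoxy-2,3-dihydro-1-benzofuran-3-carboxylate (cis) | COc1cc([C@H]2Oc3c(OC)cc(CO)cc3[C@H]2C(=O)OCC)ccc1OCc1ccccc1 | intermediate (not isolated)
8 | ethyl (2S,3S)-2-[4-(benzyloxy)-3-methoxyphenyl]-5-(hydroxymethyl)-7-methoxy-2,3-dihydro-1-benzofuran-3-carboxylate (trans) | COc1cc([C@H]2Oc3c(OC)cc(CO)cc3[C@@H]2C(=O)OCC)ccc1OCc1ccccc1 | intermediate (not isolated)
9 | [(2S,3R)-2-[4-(benzyloxy)-3-methoxyphenyl]-7-methoxy-2,3-dihydro-1-benzofuran-3,5-diyl]dimethanol (trans) | COc1cc([C@H]2Oc3c(OC)cc(CO)cc3[C@@H]2CO)ccc1OCc1ccccc1 | intermediate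
10 | {(2S,3R)-2-[4-(benzyloxy)-3-methoxyphenyl]-5-(bromomethyl)-7-methoxy-2,3-dihydro-1-benzofuran-3-yl}methanol | COc1cc([C@H]2Oc3c(OC)cc(CBr)cc3[C@@H]2CO)ccc1OCc1ccccc1 | intermediate
11 | triethylsilyl ether of 10 | COc1cc([C@H]2Oc3c(OC)cc(CBr)cc3[C@@H]2CO[Si](CC)(CC)CC)ccc1OCc1ccccc1 | intermediate
12 | 4-(benzyloxy)-3-methoxybenzaldehyde | COc1cc(C=O)ccc1OCc1ccccc1 | starting material
13 | 2-[4-(benzyloxy)-3-methoxyphenyl]-1,3-dithiane | COc1cc(C2SCCCS2)ccc1OCc1ccccc1 | intermediate
14 | (5R)-5-{[(1R,2S,5R)-5-methyl-2-(propan-2-yl)cyclohexyl]oxy}furan-2(5H)-one | O=C1C=C[C@H](O[C@@H]2C[C@H](C)CC[C@H]2C(C)C)O1 | starting material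
15 | 2-lithio-2-[4-(benzyloxy)-3-methoxyphenyl]-1,3-dithiane | [Li]C1(SCCCS1)c1ccc(OCc2ccccc2)c(OC)c1 | intermediate (not isolated)
16 | lithium enolate of the Michael adduct of 15 and 14 (dithianyl group anti to menthyloxy) | [Li]OC1=C[C@@H](C2(SCCCS2)c2ccc(OCc3ccccc3)c(OC)c2)[C@H](O[C@@H]2C[C@H](C)CC[C@H]2C(C)C)O1 | intermediate (not isolated)
17 | (3R,4R,5R)-4-{2-[4-(benzyloxy)-3-methoxyphenyl]-1,3-dithian-2-yl}-3-{[(2S,3R)-2-[4-(benzyloxy)-3-methoxyphenyl]-7-methoxy-3-(triethylsilyloxymethyl)-2,3-dihydro-1-benzofuran-5-yl]methyl}-5-[(1R,2S,5R)-menthyloxy]oxolan-2-one | COc1cc([C@H]2Oc3c(OC)cc(C[C@H]4C(=O)O[C@@H](O[C@@H]5C[C@H](C)CC[C@H]5C(C)C)[C@@H]4C4(SCCCS4)c4ccc(OCc5ccccc5)c(OC)c4)cc3[C@@H]2CO[Si](CC)(CC)CC)ccc1OCc1ccccc1 | intermediate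
18 | (2R,3R)-3-{2-[4-(benzyloxy)-3-methoxyphenyl]-1,3-dithian-2-yl}-4-hydroxy-2-{[benzofuran-5-yl]methyl}butanoic acid, silyl ether still in place (formed as its potassium salt) | COc1cc([C@H]2Oc3c(OC)cc(C[C@@H](C(=O)O)[C@H](CO)C4(SCCCS4)c4ccc(OCc5ccccc5)c(OC)c4)cc3[C@@H]2CO[Si](CC)(CC)CC)ccc1OCc1ccccc1 | intermediate (not isolated)
19 | (3R,4R)-dithianyl lactone with free 3-hydroxymethyl group | COc1cc([C@H]2Oc3c(OC)cc(C[C@H]4C(=O)OC[C@@H]4C4(SCCCS4)c4ccc(OCc5ccccc5)c(OC)c4)cc3[C@@H]2CO)ccc1OCc1ccccc1 | intermediate
20 | (3R,4R)-4-[4-(benzyloxy)-3-methoxybenzoyl] lactone | COc1cc([C@H]2Oc3c(OC)cc(C[C@H]4C(=O)OC[C@@H]4C(=O)c4ccc(OCc5ccccc5)c(OC)c4)cc3[C@@H]2CO)ccc1OCc1ccccc1 | intermediate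
21 | (3R,4R)-4-{(R)-[4-(benzyloxy)-3-methoxyphenyl](hydroxy)methyl} lactone, di-O-benzyl target | COc1cc([C@H]2Oc3c(OC)cc(C[C@H]4C(=O)OC[C@@H]4[C@@H](O)c4ccc(OCc5ccccc5)c(OC)c4)cc3[C@@H]2CO)ccc1OCc1ccccc1 | intermediate
22 | (3R,4R)-4-[(R)-hydroxy(4-hydroxy-3-methoxyphenyl)methyl]-3-{[(2S,3R)-2-(4-hydroxy-3-methoxyphenyl)-3-(hydroxymethyl)-7-methoxy-2,3-dihydro-1-benzofuran-5-yl]methyl}oxolan-2-one (CNP0233460.1) | COc1cc([C@H]2Oc3c(OC)cc(C[C@H]4C(=O)OC[C@@H]4[C@@H](O)c4ccc(O)c(OC)c4)cc3[C@@H]2CO)ccc1O | target

**Step count and risks**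
Total step count: 12. Longest linear sequence: 11 (steps 1–6, then 8–12); step 7 is a one-step side branch.

Step 3 (key step). The rhodium carbene may be intercepted by the formyl group of a second molecule (carbonyl ylide formation) or dimerise, and the crowded 3-methoxy-flanked ether may erode the discrimination between the two benzylic hydrogens. The fallback takes the formyl group out of the insertion substrate. Setting out from 5, NaBH4 in MeOH at 0 °C should reduce only the aldehyde, since the diazo ester is inert to borohydride, to give diazo alcohol F1. Acetylation (Ac2O, pyridine) gives diazo acetate F2. The same dirhodium-catalysed insertion on this acceptor-free, more electron-rich aryl ether should give cis acetoxymethyl ester F3. NaOEt in EtOH then removes the acetate and epimerises C3, which comes back to the route at 8, reduced on with LiBH4 to 9 as in step 4.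

Step 2. Oxidative addition and diazoacetate transfer at the hindered ortho-alkoxy iodide may be slow, so that palladium-carbene formation and loss of the diazo group compete. The fallback separates carbon–carbon bond formation from diazo installation. Setting out from 3, a Migita–Kosugi–Stille coupling with ethyl (tributylstannyl)acetate (PdCl2[P(o-tol)3]2, ZnBr2, DMF, 80 °C), which tolerates the aldehyde, should give arylacetate F4. Regitz diazo transfer (4-acetamidobenzenesulfonyl azide, DBU, MeCN, 0 °C → rt) at the benzylic ester position then comes back to the route at 5.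

Step 11. The reagent-controlled hydride delivery is mismatched with the Felkin–Anh bias of the alpha-branched ketone, so facial selectivity may be poor. The fallback uses substrate control followed by inversion. Setting out from 20, LiBH(s-Bu)3 in THF at −78 °C should follow the substrate bias and give the (S)-carbinol F5. Mitsunobu esterification with 4-nitrobenzoic acid (PPh3, DIAD) inverts the benzylic centre and also acylates the primary alcohol, giving bis(4-nitrobenzoate) F6. Mild methanolysis (K2CO3, MeOH, 0 °C) removes both esters and comes back to the route at 21.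

**Further compounds**
F1 | step 3 | ethyl 2-(2-{[4-(benzyloxy)-3-methoxybenzyl]oxy}-5-(hydroxymethyl)-3-methoxyphenyl)-2-diazoacetate | CCOC(=O)C(=[N+]=[N-])c1cc(CO)cc(OC)c1OCc1ccc(OCc2ccccc2)c(OC)c1
F2 | step 3 | ethyl 2-(5-(acetoxymethyl)-2-{[4-(benzyloxy)-3-methoxybenzyl]oxy}-3-methoxyphenyl)-2-diazoacetate | CCOC(=O)C(=[N+]=[N-])c1cc(COC(C)=O)cc(OC)c1OCc1ccc(OCc2ccccc2)c(OC)c1
F3 | step 3 | ethyl (2S,3R)-5-(acetoxymethyl)-2-[4-(benzyloxy)-3-methoxyphenyl]-7-methoxy-2,3-dihydro-1-benzofuran-3-carboxylate (cis) | COc1cc([C@H]2Oc3c(OC)cc(COC(C)=O)cc3[C@H]2C(=O)OCC)ccc1OCc1ccccc1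
F4 | step 2 | ethyl 2-(2-{[4-(benzyloxy)-3-methoxybenzyl]oxy}-5-formyl-3-methoxyphenyl)acetate | CCOC(=O)Cc1cc(C=O)cc(OC)c1OCc1ccc(OCc2ccccc2)c(OC)c1
F5 | step 11 | (S)-carbinol epimer of 21 | COc1cc([C@H]2Oc3c(OC)cc(C[C@H]4C(=O)OC[C@@H]4[C@H](O)c4ccc(OCc5ccccc5)c(OC)c4)cc3[C@@H]2CO)ccc1OCc1ccccc1
F6 | step 11 | bis(4-nitrobenzoate) of 21 with (R)-configured benzylic ester | COc1cc([C@H]2Oc3c(OC)cc(C[C@H]4C(=O)OC[C@@H]4[C@@H](OC(=O)c4ccc(cc4)[N+](=O)[O-])c4ccc(OCc5ccccc5)c(OC)c4)cc3[C@@H]2COC(=O)c2ccc(cc2)[N+](=O)[O-])ccc1OCc1ccccc1
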